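**Strategy.** The route rests on cutting the bicyclo[2.2.2]octenone at the two bonds that join its alkene (the ring E butenolide carbons) to the methyl-bearing and the CH2O-bearing bridgeheads. These bridgeheads are the 1,4-termini of a 2-silyloxy-1,3-cyclohexadiene (ring D), and the alkene with the lactone carbonyl is a propiolate already tethered through the ring E CH2–O. One intramolecular Diels–Alder reaction therefore closes the bicycle and the butenolide and sets both bridgeheads from the spiro carbon. Its precursor is a spiro[5.5] dienol ether whose ring B stereocentres are relayed from one catalytic conjugate addition through a temporary cis-fused γ-lactone; ring C (enolate alkylation) and ring A (metathesis) follow.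

Key step: step 15

Remark on labels: ring A = unsaturated δ-lactone; ring B = cyclohexane; ring C = cyclopentane; ring D = the six-membered ring of the bicycle that holds the ketone and the spiro carbon; ring E = butenolide. On ring B, β is the face that carries the CH2X carbon next to the spiro centre and α is the other face.

Remark on the chemistry: the methyl-bearing CH of the side chain introduced in step 2 is carried as a mixture of epimers (drawn without configuration) until it becomes sp2 in step 14. Compounds 1 and 4 and all named reagents are assumed to be commercially available.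

Step 1
Reactants: 1 2-methylpent-1-en-3-one
Product: 3 bromo ketal, via bromo ketone 2 (not isolated)
Conditions: HBr (gas), ethane-1,2-diol, 1,4-dioxane, 5 °C → rt
Reagents that add atoms: hydrogen bromide (Br); ethane-1,2-diol (OCCO)
Why: Conjugate addition of HBr to the enone followed by in situ acid-catalysed ketalisation should give the β-bromo ketal, as in the standard preparation of bromoethyl dioxolanes from vinyl ketones; the new methine is racemic and of no consequence.

Step 2
Reactants: 3 bromo ketal; 4 methyl 3-oxocyclohex-1-ene-1-carboxylate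
Product: 8 keto lactone, via dialkylzinc 5 (not isolated), via zinc enolate 6 (not isolated), via hydroxymethyl keto ester 7 (not isolated)
Conditions: 3, Mg, THF; ZnCl2 (0.5 equiv); then 4, Cu(OTf)2 (2.5 mol%), chiral sulfonate-bearing imidazolinium salt (Hoveyda type, 2.5 mol%), Et2O, −30 °C; then CH2O (gas), −78 → −20 °C; aq. NH4Cl; then TsOH·H2O, CH2Cl2, rt
Reagents that add atoms: formaldehyde (C=O)
Why: Copper-catalysed asymmetric conjugate addition of the dialkylzinc to the β-ester enone should set the quaternary carbon β to the ketone under ligand control (ligand antipode chosen for the configuration drawn), the zinc enolate should be trapped by formaldehyde anti to the new alkyl group (tandem aldol reaction), and acid then closes the cis γ-lactone between CH2OH and the ester, which also funnels any epimer at the enolisable CH.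

Step 3
Reactants: 8 keto lactone
Product: 9 hydroxymethylene ketone
Conditions: LiN(iPr)2, THF, −78 °C; then CF3CH2OCHO, −78 °C; aq. HCl
Reagents that add atoms: 2,2,2-trifluoroethyl formate (O=COCC(F)(F)F)
Why: Kinetic deprotonation should occur at the only unhindered α-CH2 (the other α-carbon is the ring-fusion CH) and Claisen-type formylation then gives the enolised β-keto aldehyde.

Step 4
Reactants: 9 hydroxymethylene ketone
Product: 10 formyl isopropenyl ketone
Conditions: Pb(OAc)4, tributyl(prop-1-en-2-yl)stannane, CHCl3, rt; then 9, pyridine, 40 °C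
Reagents that add atoms: tributyl(prop-1-en-2-yl)stannane (CC(=C)[Sn](CCCC)(CCCC)CCCC)
Why: Pinhey α-alkenylation (ligand coupling of the β-dicarbonyl with the alkenyllead triacetate) should create the quaternary carbon, with the isopropenyl group delivered axially to the α face, anti to the lactone CH2 on the convex side of the cis-fused bicycle, which leaves the formyl group β.

Step 5
Reactants: 10 formyl isopropenyl ketone
Product: 11 vinyl isopropenyl ketone
Conditions: Ph3PCH3Br, KN(SiMe3)2, THF, −78 → 0 °C
Reagents that add atoms: methyltriphenylphosphonium bromide (C[P+](c1ccccc1)(c1ccccc1)c1ccccc1.[Br-])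
Why: Wittig methylenation should be selective for the aldehyde over the doubly neopentyl ketone and the lactone.

Step 6
Reactants: 11 vinyl isopropenyl ketone
Product: 13 silyl ether, via tertiary alcohol 12 (not isolated)
Conditions: MeLi, CeCl3, THF, −78 °C; then TBSOTf, 2,6-lutidine, −78 → 0 °C
Reagents that add atoms: methyllithium ([Li]C); tert-butyldimethylsilyl trifluoromethanesulfonate (CC(C)(C)[Si](C)(C)OS(=O)(=O)C(F)(F)F)
Why: 1,2-Addition of the organocerium reagent to the hindered ketone should occur equatorially from the α face, because axial attack is blocked by the syn-axial lactone carbonyl carbon at the ring fusion (as in 3,3,5-trimethylcyclohexanone), giving the β-alkoxide, which is silylated in situ before it can transacylate.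

Step 7
Reactants: 13 silyl ether
Product: 15 dimethylcarbinol, via organomercurial 14 (not isolated)
Conditions: Hg(OAc)2, THF/H2O, rt; then NaBH4, 3 M NaOH, 0 °C
Reagents that add atoms: water (O)
Why: Markovnikov oxymercuration–demercuration should hydrate the 1,1-disubstituted alkene faster than the monosubstituted vinyl group; no stereocentre is formed.

Step 8
Reactants: 15 dimethylcarbinol
Product: 16 ethyl ketone
Conditions: pyridinium p-toluenesulfonate, acetone/H2O, 55 °C
Reagents that add atoms: water (O)
Why: Acid-catalysed ketal hydrolysis should unmask the side-chain ketone while the tertiary silyl ether, the tertiary alcohol and the lactone survive.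

Step 9
Reactants: 16 ethyl ketone
Product: 17 spiro enol dione
Conditions: KOtBu, THF, 0 °C → rt; aq. HCl
Reagents that add atoms: none
Why: Intramolecular Claisen (Dieckmann-type) condensation: the ethyl ketone enolate should attack the lactone carbonyl in a 6-exo-trig closure to form ring D as a 2-methyl-1,3-dione whose enolate is the thermodynamic sink, releasing the lactone oxygen as the primary alcohol.

Step 10
Reactants: 17 spiro enol dione
Product: 18 vinylogous ester
Conditions: Me3SiCHN2, MeOH/toluene, 0 °C
Reagents that add atoms: (trimethylsilyl)diazomethane (C[Si](C)(C)C=[N+]=[N-])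
Why: O-Methylation of the vinylogous acid should occur at the enol oxygen remote from the spiro carbon, giving the vinylogous ester whose carbonyl sits next to the spiro centre.

Step 11
Reactants: 18 vinylogous ester
Product: 19 chloride
Conditions: N-chlorosuccinimide, PPh3, CH2Cl2, −20 → 0 °C
Reagents that add atoms: N-chlorosuccinimide (ClN1C(=O)CCC1=O)
Why: Appel-type chlorination should convert the primary alcohol only, the hindered tertiary alcohol being inert.

Step 12
Reactants: 19 chloride
Product: 21 hydroxymethyl enone, via carbinol adduct 20 (not isolated)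
Conditions: Bu3SnCH2OCH(CH3)OEt, n-BuLi, THF, −78 °C; then 19, −78 → −40 °C; then 1 M HCl, THF, rt
Reagents that add atoms: tributyl[(1-ethoxyethoxy)methyl]stannane (CCCC[Sn](CCCC)(CCCC)COC(C)OCC)
Why: Stork–Danheiser sequence: 1,2-addition of the α-alkoxymethyllithium to the vinylogous ester carbonyl, then acid-induced enol ether hydrolysis, dehydration with carbonyl transposition and cleavage of the ethoxyethyl acetal should give the enone with its free CH2OH.

Step 13
Reactants: 21 hydroxymethyl enone
Product: 22 propiolate
Conditions: propiolic acid, DCC, DMAP (cat.), CH2Cl2, −20 → 0 °C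
Reagents that add atoms: propiolic acid (C#CC(=O)O)
Why: Steglich esterification should acylate the primary allylic alcohol only.

Step 14
Reactants: 22 propiolate
Product: 23 silyl dienol ether
Conditions: Et3SiOTf, Et3N, CH2Cl2, −78 → 0 °C
Reagents that add atoms: triethylsilyl trifluoromethanesulfonate (CC[Si](CC)(CC)OS(=O)(=O)C(F)(F)F)
Why: Soft enolisation should remove the α′ proton of the enone to give the cross-conjugated 2-silyloxy-1,3-diene and silylate the tertiary alcohol; the side-chain epimers converge here.

Step 15
Reactants: 23 silyl dienol ether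
Product: 25 tricyclic keto lactone, via cycloadduct 24 (not isolated)
Conditions: toluene (0.01 M), BHT, 130 °C, sealed tube; then 1 M HCl, THF, 0 °C
Reagents that add atoms: none
Why: Heating should bring the tethered propiolate over the 2-silyloxy-1,3-cyclohexadiene of ring D for a concerted, asynchronous [4+2] cycloaddition in which the ester-bearing alkyne carbon bonds to the CH2O-bearing diene terminus and the terminal alkyne carbon bonds to the methyl-bearing terminus; the closest known reaction type is the type 1 intramolecular Diels–Alder reaction of ester-tethered alkynoates with cyclohexadienol silyl ethers, which gives bicyclo[2.2.2]octadienes. Two rings close: the new six-membered ring that completes the bicyclo[2.2.2]octadiene by 1,4-addition across the ring D diene, and the five-membered ring E lactone, closed through the three-atom ester tether as the fused five-ring of a type 1 process. Both bridgehead stereocentres arise together from the choice of diene face, which the spiro carbon of ring B controls. The step needs π-facial selectivity only (regiochemistry is fixed by the tether): the alkyne must add to the face flanked by the ring B CH2 and anti to the ring B CH that carries the chloromethyl group, and that CH with its CH2Cl and the neighbouring quaternary silyloxy carbon should shield the other face. Dilute acid in the work-up then hydrolyses the enol ether to the ketone and frees the tertiary alcohol.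

Step 16
Reactants: 25 tricyclic keto lactone
Product: 26 pentacyclic ketone
Conditions: KN(SiMe3)2 (2.2 equiv), THF, −78 → 0 °C
Reagents that add atoms: none
Why: Intramolecular enolate C-alkylation (5-exo-tet) at the only enolisable α-carbon should close ring C, and the new quaternary centre can form only on the face that the chloromethyl tether reaches.

Step 17
Reactants: 26 pentacyclic ketone
Product: 27 acrylate
Conditions: acryloyl chloride, iPr2NEt, DMAP, CH2Cl2, 0 → 40 °C
Reagents that add atoms: acryloyl chloride (C=CC(=O)Cl)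
Why: DMAP-catalysed acylation should esterify the only free hydroxyl, the other tertiary oxygen being silylated.

Step 18
Reactants: 27 acrylate
Product: 28 silyl andibenin B
Conditions: second-generation Hoveyda–Grubbs catalyst (10 mol%), toluene, 80 °C
Reagents that add atoms: none
Why: Ring-closing metathesis of the acrylate with the vinyl group should give the α,β-unsaturated δ-lactone of ring A, cis by ring size, while the trisubstituted conjugated alkene of the bicycle stays inert.

Step 19
Reactants: 28 silyl andibenin B
Product: 29 andibenin B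
Conditions: HF·pyridine, pyridine/THF, 0 °C → rt
Reagents that add atoms: none
Why: Acidic fluoride desilylation should free the tertiary alcohol without forming an alkoxide that could transacylate onto the ring A lactone.

**Compound list**

1 | 2-methylpent-1-en-3-one | CCC(=O)C(C)=C | starting material
2 | 1-bromo-2-methylpentan-3-one (racemic) | CCC(=O)C(C)CBr | intermediate
3 | 2-(1-bromopropan-2-yl)-2-ethyl-1,3-dioxolane (racemic) | CCC1(OCCO1)C(C)CBr | intermediate
4 | methyl 3-oxocyclohex-1-ene-1-carboxylate | COC(=O)C1=CC(=O)CCC1 | starting material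
5 | bis[2-(2-ethyl-1,3-dioxolan-2-yl)propyl]zinc | CCC1(OCCO1)C(C)C[Zn]CC(C)C1(CC)OCCO1 | intermediate
6 | alkylzinc enolate of methyl 1-[2-(2-ethyl-1,3-dioxolan-2-yl)propyl]-3-oxocyclohexane-1-carboxylate, quaternary carbon configured as in 8 | COC(=O)[C@]1(CC(C)C2(CC)OCCO2)CCCC(O[Zn]CC(C)C2(CC)OCCO2)=C1 | intermediate
7 | methyl 1-[2-(2-ethyl-1,3-dioxolan-2-yl)propyl]-2-(hydroxymethyl)-3-oxocyclohexane-1-carboxylate, CH2OH cis to CO2Me | COC(=O)[C@]1(CC(C)C2(CC)OCCO2)CCCC(=O)[C@@H]1CO | intermediate
8 | cis-fused keto lactone: 7a-[2-(2-ethyl-1,3-dioxolan-2-yl)propyl]hexahydro-2-benzofuran-1,4-dione (C-1 lactone carbonyl, C-4 ketone) | O=C1CCC[C@@]2(CC(C)C3(CC)OCCO3)C(=O)OC[C@@H]12 | intermediate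
9 | 5-(hydroxymethylidene) derivative of 8 (enolised β-keto aldehyde) | O=C1C(=CO)CC[C@@]2(CC(C)C3(CC)OCCO3)C(=O)OC[C@@H]12 | intermediate
10 | 5-formyl-5-(prop-1-en-2-yl) derivative of 8; formyl β (face of the lactone ring), isopropenyl α | O=C[C@@]1(C(C)=C)CC[C@@]2(CC(C)C3(CC)OCCO3)C(=O)OC[C@H]2C1=O | intermediate
11 | 5-ethenyl-5-(prop-1-en-2-yl) analogue of 10; ethenyl β | C=C[C@@]1(C(C)=C)CC[C@@]2(CC(C)C3(CC)OCCO3)C(=O)OC[C@H]2C1=O | intermediate
12 | 4-hydroxy-4-methyl lactone from 11; OH β, CH3 α | C=C[C@@]1(C(C)=C)CC[C@@]2(CC(C)C3(CC)OCCO3)C(=O)OC[C@H]2[C@@]1(C)O | intermediate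
13 | tert-butyldimethylsilyl ether of 12 | C=C[C@@]1(C(C)=C)CC[C@@]2(CC(C)C3(CC)OCCO3)C(=O)OC[C@H]2[C@@]1(C)O[Si](C)(C)C(C)(C)C | intermediate
14 | 5-[1-(acetoxymercurio)-2-hydroxypropan-2-yl] analogue of 13 (carbinol epimers) | C=C[C@@]1(C(C)(O)C[Hg]OC(C)=O)CC[C@@]2(CC(C)C3(CC)OCCO3)C(=O)OC[C@H]2[C@@]1(C)O[Si](C)(C)C(C)(C)C | intermediate
15 | 5-ethenyl-5-(2-hydroxypropan-2-yl) analogue of 13; ethenyl β, dimethylcarbinol α | C=C[C@@]1(C(C)(C)O)CC[C@@]2(CC(C)C3(CC)OCCO3)C(=O)OC[C@H]2[C@@]1(C)O[Si](C)(C)C(C)(C)C | intermediate
16 | 15 with the dioxolane hydrolysed: 7a-(2-methyl-3-oxopentyl) side chain | C=C[C@@]1(C(C)(C)O)CC[C@@]2(CC(C)C(=O)CC)C(=O)OC[C@H]2[C@@]1(C)O[Si](C)(C)C(C)(C)C | intermediate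
17 | 9-ethenyl-3-hydroxy-7-(hydroxymethyl)-9-(2-hydroxypropan-2-yl)-2,4,8-trimethyl-8-[(tert-butyldimethylsilyl)oxy]spiro[5.5]undec-2-en-1-one; on ring B (C-6 to C-11) C-1, 7-CH2OH, 8-OSi and 9-ethenyl are β | C=C[C@@]1(C(C)(C)O)CC[C@]2(CC(C)C(O)=C(C)C2=O)[C@@H](CO)[C@@]1(C)O[Si](C)(C)C(C)(C)C | intermediate
18 | 3-methoxy analogue of 17 (methyl vinylogous ester, carbonyl at C-1) | C=C[C@@]1(C(C)(C)O)CC[C@]2(CC(C)C(OC)=C(C)C2=O)[C@@H](CO)[C@@]1(C)O[Si](C)(C)C(C)(C)C | intermediate
19 | 7-(chloromethyl) analogue of 18 | C=C[C@@]1(C(C)(C)O)CC[C@]2(CC(C)C(OC)=C(C)C2=O)[C@@H](CCl)[C@@]1(C)O[Si](C)(C)C(C)(C)C | intermediate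
20 | 1-[(1-ethoxyethoxy)methyl]-1-hydroxy-3-methoxy adduct of 19 (carbinol epimers) | C=C[C@@]1(C(C)(C)O)CC[C@]2(CC(C)C(OC)=C(C)C2(O)COC(C)OCC)[C@@H](CCl)[C@@]1(C)O[Si](C)(C)C(C)(C)C | intermediate
21 | 7-(chloromethyl)-9-ethenyl-1-(hydroxymethyl)-9-(2-hydroxypropan-2-yl)-2,4,8-trimethyl-8-[(tert-butyldimethylsilyl)oxy]spiro[5.5]undec-1-en-3-one | C=C[C@@]1(C(C)(C)O)CC[C@]2(CC(C)C(=O)C(C)=C2CO)[C@@H](CCl)[C@@]1(C)O[Si](C)(C)C(C)(C)C | intermediate
22 | prop-2-ynoate ester of the 1-CH2OH of 21 | C=C[C@@]1(C(C)(C)O)CC[C@]2(CC(C)C(=O)C(C)=C2COC(=O)C#C)[C@@H](CCl)[C@@]1(C)O[Si](C)(C)C(C)(C)C | intermediate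
23 | 3-(triethylsilyloxy)spiro[5.5]undeca-1,3-diene from 22, with the 9-dimethylcarbinol as its triethylsilyl ether | C=C[C@@]1(C(C)(C)O[Si](CC)(CC)CC)CC[C@]2(CC(C)=C(O[Si](CC)(CC)CC)C(C)=C2COC(=O)C#C)[C@@H](CCl)[C@@]1(C)O[Si](C)(C)C(C)(C)C | intermediate
24 | Diels–Alder adduct: bicyclo[2.2.2]octadiene silyl enol ether with fused butenolide (ring E), spiro-linked to ring B | C=C[C@@]1(C(C)(C)O[Si](CC)(CC)CC)CC[C@]2(C[C@@]3(C)C=C4C(=O)OC[C@]42C(C)=C3O[Si](CC)(CC)CC)[C@@H](CCl)[C@@]1(C)O[Si](C)(C)C(C)(C)C | intermediate
25 | bicyclo[2.2.2]octenone with fused butenolide; bridges CH(CH3)–C(=O), CH=C (butenolide alkene) and CH2–spiro carbon; ring B carries CH2Cl, C(CH3)(OSi), C(ethenyl)(CMe2OH); ketone α-CH epimers | C=C[C@@]1(C(C)(C)O)CC[C@]2(C[C@@]3(C)C=C4C(=O)OC[C@]42C(C)C3=O)[C@@H](CCl)[C@@]1(C)O[Si](C)(C)C(C)(C)C | intermediate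
26 | 25 with the ketone α-carbon bonded to the former CH2Cl carbon (ring C closed) | C=C[C@@]2(C(C)(C)O)CC[C@@]13C[C@@]4(C)C=C5C(=O)OC[C@]51[C@@](C)(C[C@H]3[C@@]2(C)O[Si](C)(C)C(C)(C)C)C4=O | intermediate
27 | acrylate ester of the dimethylcarbinol of 26 | C=C[C@@]2(C(C)(C)OC(=O)C=C)CC[C@@]13C[C@@]4(C)C=C5C(=O)OC[C@]51[C@@](C)(C[C@H]3[C@@]2(C)O[Si](C)(C)C(C)(C)C)C4=O | intermediate
28 | andibenin B tert-butyldimethylsilyl ether (ring A closed) | CC1(C)OC(=O)C=C[C@]12CC[C@@]13C[C@@]4(C)C=C5C(=O)OC[C@]51[C@@](C)(C[C@H]3[C@@]2(C)O[Si](C)(C)C(C)(C)C)C4=O | intermediate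
29 | andibenin B | CC1(C)OC(=O)C=C[C@]12CC[C@@]13C[C@@]4(C)C=C5C(=O)OC[C@]51[C@@](C)(C[C@H]3[C@@]2(C)O)C4=O | target

**Totals.** Total step count: 19. Longest linear sequence: 19 steps (1 → 29); compound 4 enters in step 2.

**Steps most likely to fail and their fallbacks**

Step 15. The ester tether must reach its reactive conformation and a quaternary carbon is made at the methyl-bearing diene terminus. Cycloaddition may therefore be slower than thermal decomposition or desilylation of the dienol ether, and facial discrimination by ring B may be incomplete. The fallback uses a more reactive alkyne equivalent and sets out from 21. Esterification with (E)-3-(phenylsulfonyl)acrylic acid (DCC, DMAP) should give the sulfonylacrylate F1. Soft enolisation (Et3SiOTf, Et3N) should give the silyl dienol ether F2. Its intramolecular Diels–Alder reaction at 80–100 °C with acidic work-up should give the sulfonyl ketone F3. Elimination of benzenesulfinate with DBU then installs the conjugated alkene, and the route is rejoined at 25.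

Step 14. The amine may trigger oligomerisation of the terminal propiolate, the alkyne may be C-silylated, or deprotonation may occur at the γ-CH2 instead of the α′-CH. The fallback forms the diene before any alkyne is present and sets out from 21. Et3SiOTf and Et3N should give the tris(triethylsilyl) dienol ether F4. An intermolecular Diels–Alder reaction with methyl propiolate (toluene, 110 °C) should give the bicyclic ester F5; the 2-silyloxy group directs the unsubstituted alkyne carbon to the methyl-bearing terminus. HCl in MeOH/THF then removes the silyl groups and lets the freed CH2OH lactonise onto the adjacent ester, which rejoins the route at 25.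

Step 12. Addition to the carbonyl flanked by the spiro centre may fail for steric reasons, or the intermediate tertiary alkoxide may cyclise onto the chloromethyl group. The fallback uses a smaller carbon nucleophile and no alkoxide, and sets out from 19. Corey–Chaykovsky methylenation with dimethylsulfonium methylide (Me3S+ I−, KN(SiMe3)2, THF, −10 °C) should give the spiro epoxide F6. Aqueous HCl in THF should then open the epoxide vinylogously as the enol ether hydrolyses, giving the hydroxymethyl enone and rejoining the route at 21.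

Further compounds
F1 | step 15 | (E)-3-(phenylsulfonyl)acrylate ester of 21 | C=C[C@@]1(C(C)(C)O)CC[C@]2(CC(C)C(=O)C(C)=C2COC(=O)/C=C/S(=O)(=O)c3ccccc3)[C@@H](CCl)[C@@]1(C)O[Si](C)(C)C(C)(C)C
F2 | step 15 | triethylsilyl dienol ether of F1 with the dimethylcarbinol silylated | C=C[C@@]1(C(C)(C)O[Si](CC)(CC)CC)CC[C@]2(CC(C)=C(O[Si](CC)(CC)CC)C(C)=C2COC(=O)/C=C/S(=O)(=O)c3ccccc3)[C@@H](CCl)[C@@]1(C)O[Si](C)(C)C(C)(C)C
F3 | step 15 | phenylsulfonyl-substituted bicyclo[2.2.2]octanone lactone (saturated analogue of 25 carrying SO2Ph on the CH next to the methyl-bearing bridgehead) | C=C[C@@]1(C(C)(C)O)CC[C@]2(C[C@@]3(C)C(S(=O)(=O)c4ccccc4)C4C(=O)OC[C@]42C(C)C3=O)[C@@H](CCl)[C@@]1(C)O[Si](C)(C)C(C)(C)C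
F4 | step 14 | tris(triethylsilyl) derivative of 21: dienol ether, CH2O–Si and dimethylcarbinol O–Si | C=C[C@@]1(C(C)(C)O[Si](CC)(CC)CC)CC[C@]2(CC(C)=C(O[Si](CC)(CC)CC)C(C)=C2CO[Si](CC)(CC)CC)[C@@H](CCl)[C@@]1(C)O[Si](C)(C)C(C)(C)C
F5 | step 14 | bicyclo[2.2.2]octadiene methyl ester from F4 and methyl propiolate | C=C[C@@]1(C(C)(C)O[Si](CC)(CC)CC)CC[C@]2(C[C@@]3(C)C=C(C(=O)OC)[C@]2(CO[Si](CC)(CC)CC)C(C)=C3O[Si](CC)(CC)CC)[C@@H](CCl)[C@@]1(C)O[Si](C)(C)C(C)(C)C
F6 | step 12 | spiro epoxide from 19 (oxirane on the former carbonyl carbon, epimers) | C=C[C@@]1(C(C)(C)O)CC[C@]2(CC(C)C(OC)=C(C)C23CO3)[C@@H](CCl)[C@@]1(C)O[Si](C)(C)C(C)(C)C
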